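The cyclohexane ring is numbered C1 (quaternary: methyl C10, chlorovinyl C8=C9), C2, C3 (Br, C7H2Br), C4 (Cl), C5, C6 (Cl). Everything rests on the C1–C6 bond, which joins the quaternary carbon to its chlorinated neighbour. A boat Ireland–Claisen rearrangement of a δ-lactone forms this bond, exchanges the lactone for the carbocycle and sets C1 and C6 in one operation, with chlorine arriving on an (E)-chlorovinyl group so that no substitution at neopentylic C6 is needed. The precursor is a 6-[(E)-2-chlorovinyl]-3-methyl-δ-lactone whose future C3 is masked as a 1,3-dithiane and whose C4 carbinol centre comes from an asymmetric ynone reduction.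

Key step: step 9

Remarks on the chemistry:
- The methyl-bearing centre of the lactone is erased in the ketene acetal; enantiopure bromo alcohol 1 is used only so that every intermediate is one diastereomer, and the racemate would serve as well.
- The rearrangement keeps the ring size at six (lactone to carbocycle); it is not a contraction.
- Electrophilic chlorine in combination with silver salts would cleave the dithiane, so the alkyne is chlorinated through its lithium acetylide instead.
- Chlorine at C4 is brought in by hydroxylation and SN2 inversion, because direct electrophilic chlorination of the C3–C4 enolate is expected to place chlorine trans to the C6 chlorine.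

Step 1
Reactants: 1 (R)-3-bromo-2-methylpropan-1-ol
Product: 2 (R)-(3-bromo-2-methylpropoxy)(tert-butyl)dimethylsilane
Conditions: TBSCl, imidazole, CH2Cl2, 0 °C → rt
Reagents that add atoms: tert-butyldimethylsilyl chloride, CC(C)(C)[Si](C)(C)Cl
Why: Routine silylation of a primary alcohol; the silyl ether withstands the organolithium steps and is removed later together with the alkynyl silane.

Step 2
Reactants: 3 1,3-dithiane; 2 (R)-(3-bromo-2-methylpropoxy)(tert-butyl)dimethylsilane
Product: 5 (S)-tert-butyl[3-(1,3-dithian-2-yl)-2-methylpropoxy]dimethylsilane, via 2-lithio-1,3-dithiane 4 (not isolated)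
Conditions: n-BuLi, THF, −30 °C; then 2, DMPU, −30 °C → rt
Reagents that add atoms: none
Why: Corey–Seebach alkylation of the dithiane anion with a primary bromide; the stereocentre is β to the reacting carbon and is untouched (the descriptor changes only through priorities).

Step 3
Reactants: 5 (S)-tert-butyl[3-(1,3-dithian-2-yl)-2-methylpropoxy]dimethylsilane; 6 3-(trimethylsilyl)propynal
Product: 8 1-{2-[(S)-3-(tert-butyldimethylsilyloxy)-2-methylpropyl]-1,3-dithian-2-yl}-3-(trimethylsilyl)prop-2-yn-1-ol as a mixture of carbinol epimers, via the 2-lithiodithiane 7 (not isolated)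
Conditions: n-BuLi, THF, −20 °C; then 6, −78 °C; H2O
Reagents that add atoms: none
Why: 1,2-Addition of a 2-alkyl-2-lithio-1,3-dithiane to an aldehyde (Corey–Seebach acyl anion chemistry) joins C3 to C4; the uncontrolled carbinol centre is levelled in steps 4 and 5.

Step 4
Reactants: 8 1-{2-[(S)-3-(tert-butyldimethylsilyloxy)-2-methylpropyl]-1,3-dithian-2-yl}-3-(trimethylsilyl)prop-2-yn-1-ol
Product: 9 1-{2-[(S)-3-(tert-butyldimethylsilyloxy)-2-methylpropyl]-1,3-dithian-2-yl}-3-(trimethylsilyl)prop-2-yn-1-one
Conditions: Dess–Martin periodinane, NaHCO3, CH2Cl2, 0 °C → rt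
Reagents that add atoms: none
Why: Dess–Martin oxidation of a propargylic alcohol, a buffered oxidant that leaves thioacetals and silyl ethers alone.

Step 5
Reactants: 9 1-{2-[(S)-3-(tert-butyldimethylsilyloxy)-2-methylpropyl]-1,3-dithian-2-yl}-3-(trimethylsilyl)prop-2-yn-1-one
Product: 10 (R)-1-{2-[(S)-3-(tert-butyldimethylsilyloxy)-2-methylpropyl]-1,3-dithian-2-yl}-3-(trimethylsilyl)prop-2-yn-1-ol
Conditions: RuCl(p-cymene)[(S,S)-TsDPEN] (2 mol %), i-PrOH, rt
Reagents that add atoms: none
Why: Noyori asymmetric transfer hydrogenation of an alkynyl ketone, in which the alkyne takes the place of the aryl group of an aryl ketone, so the (S,S)-ligand should deliver hydride to the face that gives the carbinol named R here (the dithiane carbon outranks the alkyne); this sets C4.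

Step 6
Reactants: 10 (R)-1-{2-[(S)-3-(tert-butyldimethylsilyloxy)-2-methylpropyl]-1,3-dithian-2-yl}-3-(trimethylsilyl)prop-2-yn-1-ol
Product: 11 (R)-1-{2-[(S)-3-hydroxy-2-methylpropyl]-1,3-dithian-2-yl}prop-2-yn-1-ol
Conditions: TBAF, AcOH, THF, 0 °C → rt
Reagents that add atoms: none
Why: Fluoride cleaves the O–Si and the alkynyl C–Si bond in one operation; acetic acid buffering avoids retro-addition of the dithiane carbinol.

Step 7
Reactants: 11 (R)-1-{2-[(S)-3-hydroxy-2-methylpropyl]-1,3-dithian-2-yl}prop-2-yn-1-ol
Product: 14 (7R,10S)-7-ethynyl-10-methyl-8-oxa-1,5-dithiaspiro[5.5]undecan-9-one, via hydroxy aldehyde 12 (not isolated), via lactol 13 (not isolated)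
Conditions: TEMPO (cat.), PhI(OAc)2, CH2Cl2, rt
Reagents that add atoms: none
Why: Oxoammonium oxidation takes the primary alcohol first, the hydroxy aldehyde closes to the six-membered lactol and this is oxidised on (oxidative lactonisation of a 1,5-diol); alcohols react faster than thioacetal sulfur under these conditions.

Step 8
Reactants: 14 (7R,10S)-7-ethynyl-10-methyl-8-oxa-1,5-dithiaspiro[5.5]undecan-9-one
Product: 16 (7R,10S)-7-[(E)-2-chloroethenyl]-10-methyl-8-oxa-1,5-dithiaspiro[5.5]undecan-9-one, via alkenylzirconocene chloride 15 (not isolated)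
Conditions: Cp2Zr(H)Cl, THF, rt; then NCS (1.05 equiv), 0 °C
Reagents that add atoms: N-chlorosuccinimide, O=C1CCC(=O)N1Cl
Why: Hydrozirconation adds Zr–H syn with zirconium on the terminal carbon and N-chlorosuccinimide cleaves the C–Zr bond with retention, giving the (E)-chloroalkene; the ester is tolerated, and one equivalent of chlorinating agent at 0 °C should be consumed by the alkenylzirconium before it touches sulfur.

Step 9
Reactants: 16 (7R,10S)-7-[(E)-2-chloroethenyl]-10-methyl-8-oxa-1,5-dithiaspiro[5.5]undecan-9-one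
Product: 19 (8S,9S)-9-chloro-8-methyl-1,5-dithiaspiro[5.5]undec-10-ene-8-carboxylic acid, via trimethylsilyl ketene acetal 17 (not isolated), via trimethylsilyl ester 18 (not isolated)
Conditions: LDA, TMSCl/Et3N, THF, −78 °C; then hexane, filtration, toluene, 100 °C; then 1 M HCl, THF, rt
Reagents that add atoms: none
Why: Deprotonation at C1 with TMSCl present gives ketene acetal 17 with its C1=C8 geometry fixed by the ring, and because the C2–C3 bridge ties C1 to C4 the vinyl group on C4 can reach C1 only across the lactone, so the concerted suprafacial [3,3] shift runs through a boat (bicyclo[2.2.2]octane-like) transition state, forming C1–C6 and breaking C4–O. The closest known reaction type is the Ireland–Claisen rearrangement of 6-alkenyl δ-lactones and 6-alkenyl-1,4-dioxan-2-ones to cyclohexene- and dihydropyran-carboxylic acids, here with a chlorine on the alkene terminus. The one ring formed, the carbocycle C1–C6, closes by this pericyclic C1–C6 bonding while the ester oxygen leaves the ring, not by an ionic exo or endo cyclisation, and the ring size stays six. C6 is set by the E geometry of the alkene, which in the boat puts chlorine on the face of the carboxyl carbon C8 and opposite to methyl C10; C1 is set by the ring-locked ketene acetal together with the (R)-carbinol centre C4, which allows bonding on one face only and should give the (1S,6S) acid. The selectivity needed is [3,3] shift over ketene formation, sulfur-assisted ionisation and chloride loss, secured by trapping the enolate as it forms, by the absence of any Lewis acid, by removing the salts before heating, and by the quaternary C1 of 18, which cannot eliminate the β-chloride.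

Step 10
Reactants: 19 (8S,9S)-9-chloro-8-methyl-1,5-dithiaspiro[5.5]undec-10-ene-8-carboxylic acid
Product: 20 (8S,9S)-9-chloro-8-methyl-1,5-dithiaspiro[5.5]undecane-8-carboxylic acid
Conditions: 2-nitrobenzenesulfonylhydrazide (excess), Et3N, THF, rt
Reagents that add atoms: none
Why: Diimide reduction transfers H2 to the cis-disubstituted ring alkene without C–Cl hydrogenolysis and without a metal that sulfur could poison; it is run directly on fresh 19 so that the allylic chloride does not linger.

Step 11
Reactants: 20 (8S,9S)-9-chloro-8-methyl-1,5-dithiaspiro[5.5]undecane-8-carboxylic acid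
Product: 21 [(8S,9S)-9-chloro-8-methyl-1,5-dithiaspiro[5.5]undecan-8-yl]methanol
Conditions: BH3·THF, THF, 0 °C → rt; then MeOH, H2O
Reagents that add atoms: none
Why: Borane reduces even a hindered carboxylic acid chemoselectively, and the hindered secondary chloride and the thioketal are inert to it.

Step 12
Reactants: 21 [(8S,9S)-9-chloro-8-methyl-1,5-dithiaspiro[5.5]undecan-8-yl]methanol
Product: 22 (8S,9S)-9-chloro-8-methyl-1,5-dithiaspiro[5.5]undecane-8-carbaldehyde
Conditions: Dess–Martin periodinane, NaHCO3, CH2Cl2, rt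
Reagents that add atoms: none
Why: Dess–Martin oxidation of a neopentylic primary alcohol; the aldehyde has no α-hydrogen, so neither epimerisation nor elimination of the β-chloride is possible.

Step 13
Reactants: 22 (8S,9S)-9-chloro-8-methyl-1,5-dithiaspiro[5.5]undecane-8-carbaldehyde
Product: 23 (8S,9S)-9-chloro-8-ethynyl-8-methyl-1,5-dithiaspiro[5.5]undecane
Conditions: dimethyl (1-diazo-2-oxopropyl)phosphonate, K2CO3, MeOH, 0 °C → rt
Reagents that add atoms: dimethyl (1-diazo-2-oxopropyl)phosphonate, COP(=O)(OC)C(=[N+]=[N-])C(C)=O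
Why: Ohira–Bestmann (Seyferth–Gilbert) homologation of a non-enolisable aldehyde under mild carbonate conditions supplies C9 as a terminal alkyne.

Step 14
Reactants: 23 (8S,9S)-9-chloro-8-ethynyl-8-methyl-1,5-dithiaspiro[5.5]undecane
Product: 25 (8S,9S)-9-chloro-8-(chloroethynyl)-8-methyl-1,5-dithiaspiro[5.5]undecane, via lithium acetylide 24 (not isolated)
Conditions: n-BuLi, THF, −78 °C; then TsCl, −78 → 0 °C
Reagents that add atoms: 4-methylbenzenesulfonyl chloride, Cc1ccc(cc1)S(=O)(=O)Cl
Why: Electrophilic chlorination of a lithium acetylide by a sulfonyl chloride acting as a Cl+ donor, a reagent that does not attack the thioketal.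

Step 15
Reactants: 25 (8S,9S)-9-chloro-8-(chloroethynyl)-8-methyl-1,5-dithiaspiro[5.5]undecane
Product: 26 (8S,9S)-9-chloro-8-[(Z)-2-chloroethenyl]-8-methyl-1,5-dithiaspiro[5.5]undecane
Conditions: 2-nitrobenzenesulfonylhydrazide, Et3N, THF/i-PrOH, rt
Reagents that add atoms: none
Why: Diimide adds H2 syn to the 1-chloroalkyne (semi-reduction of a haloalkyne), which gives the (Z)-chloroalkene; the deactivated chloroalkene is reduced further only slowly.

Step 16
Reactants: 26 (8S,9S)-9-chloro-8-[(Z)-2-chloroethenyl]-8-methyl-1,5-dithiaspiro[5.5]undecane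
Product: 27 (3S,4S)-4-chloro-3-[(Z)-2-chloroethenyl]-3-methylcyclohexan-1-one
Conditions: PhI(OCOCF3)2, MeCN/H2O (9:1), 0 °C
Reagents that add atoms: water, O
Why: Oxidative hydrolysis of the thioketal with a hypervalent iodine reagent is fast at 0 °C and spares the electron-poor chloroalkene and the alkyl chloride.

Step 17
Reactants: 27 (3S,4S)-4-chloro-3-[(Z)-2-chloroethenyl]-3-methylcyclohexan-1-one
Product: 29 (2S,4S,5S)-4-chloro-5-[(Z)-2-chloroethenyl]-2-hydroxy-5-methylcyclohexan-1-one, via sodium enolate 28 (not isolated)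
Conditions: NaHMDS, THF, −78 °C; then 3-phenyl-2-(phenylsulfonyl)oxaziridine, −78 °C; AcOH
Reagents that add atoms: 3-phenyl-2-(phenylsulfonyl)oxaziridine, O=S(=O)(c1ccccc1)N1OC1c1ccccc1
Why: Kinetic deprotonation occurs away from the quaternary C1 (as with 3,3-disubstituted cyclohexanones) and gives the C3–C4 enolate, and enolate hydroxylation by the N-sulfonyloxaziridine should take place axially at C4 on the face opposite the pseudoaxial chlorovinyl group, placing the hydroxyl trans to the C6 chlorine; at −78 °C the enolate should not displace the γ-chloride.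

Step 18
Reactants: 29 (2S,4S,5S)-4-chloro-5-[(Z)-2-chloroethenyl]-2-hydroxy-5-methylcyclohexan-1-one
Product: 30 (1S,4S,5S)-5-chloro-4-[(Z)-2-chloroethenyl]-4-methyl-2-methylidenecyclohexan-1-ol
Conditions: Zn, CH2Br2, TiCl4 (excess), THF/CH2Cl2, 0 °C → rt
Reagents that add atoms: dibromomethane, BrCBr
Why: Lombardo methylenation is non-basic, so the epimerisable α-hydroxy ketone keeps its C4 configuration and the γ-chloro ketone is not exposed to an ylide base; the free hydroxyl only consumes extra reagent.

Step 19
Reactants: 30 (1S,4S,5S)-5-chloro-4-[(Z)-2-chloroethenyl]-4-methyl-2-methylidenecyclohexan-1-ol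
Product: 31 (1S,2S,4R)-2,4-dichloro-1-[(Z)-2-chloroethenyl]-1-methyl-5-methylidenecyclohexane
Conditions: Ph3P, hexachloroacetone, CH2Cl2, −20 → 0 °C
Reagents that add atoms: hexachloroacetone, O=C(C(Cl)(Cl)Cl)C(Cl)(Cl)Cl
Why: Appel-type chlorination of an allylic alcohol proceeds by SN2 displacement of the alkoxyphosphonium group with inversion and little allylic transposition, turning the axial C4 hydroxyl into the equatorial chloride cis to the C6 chlorine.

Step 20
Reactants: 31 (1S,2S,4R)-2,4-dichloro-1-[(Z)-2-chloroethenyl]-1-methyl-5-methylidenecyclohexane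
Product: 32 (1S,2R,4S,5S)-1-bromo-1-(bromomethyl)-2,4-dichloro-5-[(Z)-2-chloroethenyl]-5-methylcyclohexane
Conditions: Br2 (1.0 equiv), CH2Cl2, −78 °C
Reagents that add atoms: bromine, BrBr
Why: Ionic bromine addition takes the 1,1-disubstituted alkene in preference to the far less nucleophilic chloroalkene, and opening of the bromonium ion by bromide at tertiary C3 along the axial direction should give the epimer with bromine axial and C7H2Br equatorial, which is also expected to be the more stable one.

Compound list
1 | (R)-3-bromo-2-methylpropan-1-ol | C[C@H](CO)CBr | starting material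
2 | (R)-(3-bromo-2-methylpropoxy)(tert-butyl)dimethylsilane | C[C@H](CO[Si](C)(C)C(C)(C)C)CBr | intermediate
3 | 1,3-dithiane | C1CSCSC1 | starting material
4 | 2-lithio-1,3-dithiane | [Li]C1SCCCS1 | intermediate
5 | (S)-tert-butyl[3-(1,3-dithian-2-yl)-2-methylpropoxy]dimethylsilane | C[C@H](CO[Si](C)(C)C(C)(C)C)CC1SCCCS1 | intermediate
6 | 3-(trimethylsilyl)propynal | C[Si](C)(C)C#CC=O | starting material
7 | (S)-tert-butyl[3-(2-lithio-1,3-dithian-2-yl)-2-methylpropoxy]dimethylsilane | C[C@H](CO[Si](C)(C)C(C)(C)C)CC1([Li])SCCCS1 | intermediate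
8 | 1-{2-[(S)-3-(tert-butyldimethylsilyloxy)-2-methylpropyl]-1,3-dithian-2-yl}-3-(trimethylsilyl)prop-2-yn-1-ol (both carbinol epimers) | C[C@H](CO[Si](C)(C)C(C)(C)C)CC1(SCCCS1)C(O)C#C[Si](C)(C)C | intermediate
9 | 1-{2-[(S)-3-(tert-butyldimethylsilyloxy)-2-methylpropyl]-1,3-dithian-2-yl}-3-(trimethylsilyl)prop-2-yn-1-one | C[C@H](CO[Si](C)(C)C(C)(C)C)CC1(SCCCS1)C(=O)C#C[Si](C)(C)C | intermediate
10 | (R)-1-{2-[(S)-3-(tert-butyldimethylsilyloxy)-2-methylpropyl]-1,3-dithian-2-yl}-3-(trimethylsilyl)prop-2-yn-1-ol | C[C@H](CO[Si](C)(C)C(C)(C)C)CC1(SCCCS1)[C@H](O)C#C[Si](C)(C)C | intermediate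
11 | (R)-1-{2-[(S)-3-hydroxy-2-methylpropyl]-1,3-dithian-2-yl}prop-2-yn-1-ol | C[C@H](CO)CC1(SCCCS1)[C@H](O)C#C | intermediate
12 | (S)-3-{2-[(R)-1-hydroxyprop-2-yn-1-yl]-1,3-dithian-2-yl}-2-methylpropanal | C[C@H](C=O)CC1(SCCCS1)[C@H](O)C#C | intermediate
13 | (7R,10S)-7-ethynyl-10-methyl-8-oxa-1,5-dithiaspiro[5.5]undecan-9-ol (lactol, both anomers) | C[C@H]1CC2(SCCCS2)[C@@H](C#C)OC1O | intermediate
14 | (7R,10S)-7-ethynyl-10-methyl-8-oxa-1,5-dithiaspiro[5.5]undecan-9-one | C[C@H]1CC2(SCCCS2)[C@@H](C#C)OC1=O | intermediate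
15 | (7R,10S)-7-{(E)-2-[chlorobis(cyclopentadienyl)zirconio]ethenyl}-10-methyl-8-oxa-1,5-dithiaspiro[5.5]undecan-9-one | C[C@H]1CC2(SCCCS2)[C@@H](/C=C/[Zr](Cl)(C3C=CC=C3)C3C=CC=C3)OC1=O | intermediate
16 | (7R,10S)-7-[(E)-2-chloroethenyl]-10-methyl-8-oxa-1,5-dithiaspiro[5.5]undecan-9-one (key-step precursor: the 6-(E-chlorovinyl)-3-methyl δ-lactone with a spiro-dithiane at the pyranone C5) | C[C@H]1CC2(SCCCS2)[C@@H](/C=C/Cl)OC1=O | intermediate
17 | (7R)-7-[(E)-2-chloroethenyl]-10-methyl-9-(trimethylsilyloxy)-8-oxa-1,5-dithiaspiro[5.5]undec-9-ene | CC1=C(O[Si](C)(C)C)O[C@H](/C=C/Cl)C2(SCCCS2)C1 | intermediate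
18 | trimethylsilyl (8S,9S)-9-chloro-8-methyl-1,5-dithiaspiro[5.5]undec-10-ene-8-carboxylate | C[C@@]1(C(=O)O[Si](C)(C)C)CC2(SCCCS2)C=C[C@@H]1Cl | intermediate
19 | (8S,9S)-9-chloro-8-methyl-1,5-dithiaspiro[5.5]undec-10-ene-8-carboxylic acid (key-step product: 2-chloro-1-methylcyclohex-3-ene-1-carboxylic acid with a spiro-dithiane at ring C5) | C[C@@]1(C(=O)O)CC2(SCCCS2)C=C[C@@H]1Cl | intermediate
20 | (8S,9S)-9-chloro-8-methyl-1,5-dithiaspiro[5.5]undecane-8-carboxylic acid | C[C@@]1(C(=O)O)CC2(SCCCS2)CC[C@@H]1Cl | intermediate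
21 | [(8S,9S)-9-chloro-8-methyl-1,5-dithiaspiro[5.5]undecan-8-yl]methanol | C[C@@]1(CO)CC2(SCCCS2)CC[C@@H]1Cl | intermediate
22 | (8S,9S)-9-chloro-8-methyl-1,5-dithiaspiro[5.5]undecane-8-carbaldehyde | C[C@@]1(C=O)CC2(SCCCS2)CC[C@@H]1Cl | intermediate
23 | (8S,9S)-9-chloro-8-ethynyl-8-methyl-1,5-dithiaspiro[5.5]undecane | C[C@@]1(C#C)CC2(SCCCS2)CC[C@@H]1Cl | intermediate
24 | lithium acetylide of 23 | C[C@@]1(C#C[Li])CC2(SCCCS2)CC[C@@H]1Cl | intermediate
25 | (8S,9S)-9-chloro-8-(chloroethynyl)-8-methyl-1,5-dithiaspiro[5.5]undecane | C[C@@]1(C#CCl)CC2(SCCCS2)CC[C@@H]1Cl | intermediate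
26 | (8S,9S)-9-chloro-8-[(Z)-2-chloroethenyl]-8-methyl-1,5-dithiaspiro[5.5]undecane | C[C@@]1(/C=C\Cl)CC2(SCCCS2)CC[C@@H]1Cl | intermediate
27 | (3S,4S)-4-chloro-3-[(Z)-2-chloroethenyl]-3-methylcyclohexan-1-one | C[C@@]1(/C=C\Cl)CC(=O)CC[C@@H]1Cl | intermediate
28 | sodium enolate of 27 (C3–C4 enolate, ring numbering of the overview) | C[C@@]1(/C=C\Cl)CC(O[Na])=CC[C@@H]1Cl | intermediate
29 | (2S,4S,5S)-4-chloro-5-[(Z)-2-chloroethenyl]-2-hydroxy-5-methylcyclohexan-1-one (hydroxyl trans to the ring chlorine) | C[C@@]1(/C=C\Cl)CC(=O)[C@@H](O)C[C@@H]1Cl | intermediate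
30 | (1S,4S,5S)-5-chloro-4-[(Z)-2-chloroethenyl]-4-methyl-2-methylidenecyclohexan-1-ol | C[C@@]1(/C=C\Cl)CC(=C)[C@@H](O)C[C@@H]1Cl | intermediate
31 | (1S,2S,4R)-2,4-dichloro-1-[(Z)-2-chloroethenyl]-1-methyl-5-methylidenecyclohexane (the two ring chlorines cis) | C[C@@]1(/C=C\Cl)CC(=C)[C@H](Cl)C[C@@H]1Cl | intermediate
32 | (1S,2R,4S,5S)-1-bromo-1-(bromomethyl)-2,4-dichloro-5-[(Z)-2-chloroethenyl]-5-methylcyclohexane | C[C@@]1(/C=C\Cl)C[C@@](Br)(CBr)[C@H](Cl)C[C@@H]1Cl | target

Total step count: 20. Longest linear sequence: 20 steps (from 1; 3 and 6 enter at steps 2 and 3).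

Steps most likely to fail

Step 9. What may go wrong: the lactone enolate opens to a ketene or is C-silylated before it is trapped, or the allylic chloride ionises or undergoes a 1,3-shift at the temperature the congested boat needs. The fallback sets out from 16 and comes back at 22; it avoids the ester enolate by a neutral aliphatic Claisen rearrangement of the corresponding cyclic enol ether. DIBAL-H (CH2Cl2, −78 °C) should reduce 16 to the lactol F1. MsCl and Et3N with warming should dehydrate it to the 2-alkenyl-5-methyl-3,4-dihydro-2H-pyran F2, whose enol ether geometry is again locked by the ring. Heating F2 (toluene, sealed tube, about 180 °C, over a little K2CO3) should give, by the same boat-type [3,3] shift, the cyclohexene carbaldehyde F3 with C1 and C6 set as in 19. Diimide reduction of the ring alkene under the conditions of step 10 then gives aldehyde 22, so steps 11 and 12 fall away.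

Step 10. What may go wrong: diimide disproportionates faster than it reduces an alkene flanked by the spiro-dithiane carbon and by C6, while the allylic chloride slowly ionises or is displaced by the neighbouring carboxylate. The fallback sets out from 19 and comes back at 20; it removes the sulfur first, so that the alkene becomes part of an enone that a hydride can reduce. PhI(OCOCF3)2 in aqueous MeCN should unmask 19 to the enone acid F4. Conjugate reduction with [(Ph3P)CuH]6 (excess, benzene/THF, rt), which tolerates alkyl chlorides, should give the keto acid F5. Propane-1,3-dithiol and BF3·OEt2 in CH2Cl2 then restore the dithiane and give 20.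

Step 20. What may go wrong: poor facial selectivity when bromide opens the bromonium ion, because the axial trajectory at C3 passes the axial chlorovinyl group on C1; opening from the equatorial side gives the C3 epimer. The fallback sets out from 31 and comes back at 32; it moves the C3 centre from kinetic to thermodynamic control in a separate operation. Bromine is added as before and the crude product, containing the C3-epimeric dibromide F6, is equilibrated (for example with ZnBr2 in MeNO2 or in warm CHCl3). A tertiary–primary vicinal dibromide can exchange its two bromines through the bridged bromonium bromide ion pair, the process behind the known mutarotation of vicinal dibromides, and this exchange inverts C3. The target 32, which keeps the C7H2Br group equatorial and only bromine axial, should be the favoured epimer.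

Further compounds
F1 | step 9 | (7R,10S)-7-[(E)-2-chloroethenyl]-10-methyl-8-oxa-1,5-dithiaspiro[5.5]undecan-9-ol (lactol, both anomers) | C[C@H]1CC2(SCCCS2)[C@@H](/C=C/Cl)OC1O
F2 | step 9 | (7R)-7-[(E)-2-chloroethenyl]-10-methyl-8-oxa-1,5-dithiaspiro[5.5]undec-9-ene | CC1=CO[C@H](/C=C/Cl)C2(SCCCS2)C1
F3 | step 9 | (8S,9S)-9-chloro-8-methyl-1,5-dithiaspiro[5.5]undec-10-ene-8-carbaldehyde | C[C@@]1(C=O)CC2(SCCCS2)C=C[C@@H]1Cl
F4 | step 10 | (1S,2S)-2-chloro-1-methyl-5-oxocyclohex-3-ene-1-carboxylic acid | C[C@@]1(C(=O)O)CC(=O)C=C[C@@H]1Cl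
F5 | step 10 | (1S,2S)-2-chloro-1-methyl-5-oxocyclohexane-1-carboxylic acid | C[C@@]1(C(=O)O)CC(=O)CC[C@@H]1Cl
F6 | step 20 | (1R,2R,4S,5S)-1-bromo-1-(bromomethyl)-2,4-dichloro-5-[(Z)-2-chloroethenyl]-5-methylcyclohexane | C[C@@]1(/C=C\Cl)C[C@](Br)(CBr)[C@H](Cl)C[C@@H]1Cl
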